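**Late plateau.** Late readings stand flat: in the north-west run, starting material reads 0.1% at 120 s, and product stays below full yield. Free catalyst converts starting material to product, while protic impurity appears to consume it one to one. The north-west shortfall is 0.952 mM against 1 mM of protic impurity charged, so about 0.0477 mM of impurity survives. That remainder is a small difference of readings scattering by 0.5 percentage points, so it is rough.

| flask | starting material | protic impurity | free catalyst | remark | time |
|---|---|---|---|---|---|
| north | 20 mM | 0.32 mM | 2.6 mM | run made earlier |  |
| west | 20 mM | 0.78 mM | 2.6 mM | run made earlier |  |
| north-west | 13 mM | 1 mM | 2.6 mM | run made earlier |  |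
| noon | 20 mM | 1.00 mM | 2.6 mM |  | 2.0 min |
| autumn | 6.0 mM | 0.500 mM | 2.6 mM |  | 2.0 min |

| run | time / s | product / % | starting material / % |
|---|---|---|---|
| north | 15.0 | 98.9 | 0.1 |
| north | 40.0 | 98.7 | 0.7 |
| north | 80.0 | 98.5 | 0 |
| north | 120 | 99.2 | 0.2 |
| west | 10.0 | 93.9 | 0 |
| west | 20.0 | 96.3 | 0.6 |
| west | 50.0 | 96.1 | 0.3 |
| west | 120 | 95.2 | 0 |
| north-west | 30.0 | 92.0 | 0 |
| north-west | 60.0 | 93.1 | 0 |
| north-west | 90.0 | 93.2 | 0.3 |
| north-west | 120 | 92.4 | 0.1 |

(standard deviation of a reading: 0.5 percentage points)

- a reading or a percentage of product counts all its forms, free or not

- which one finishes higher in amount of product, in percent of the starting material charged ("neither" within 2 percentage points) (noon / autumn / neither)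
- amount of product at the end, in percent of the starting material charged, noon
- amount of product at the end, in percent of the starting material charged, autumn

**First instants.** Starting material meets free catalyst and protic impurity together. This reckoning takes the impurity's decay as first order in [protic impurity], with a rate coefficient proportional to [starting material]: a pseudo-first-order decay. The impurity exposure, ln([protic impurity] charged / [protic impurity] at the end), is then 3.04 as read from the north-west run.

**The middle.** The first readings of starting material already stand at 0.1% in the north run, 0% in the west run and 0% in the north-west run, so they do not show this stage. My assumption is a steady catalytic rate, so [starting material] falls in a straight line. At one free-catalyst charge, the exposure in this reckoning is then proportional to the square of the starting-material charge and does not depend on the impurity charge.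

**The end.** Scaling gives noon an exposure of 7.20, so nearly all of its impurity should react and product should reach 95.0%. Autumn gets 0.648, so 52.3% of its impurity should remain when starting material reaches zero, and product should reach 96.0%. The gap of 1 point is smaller than the margin of 2 points, so this reckoning says neither.

**The forecast.** It differs from my reckoning on autumn and on the choice: it names noon, with 95.1% for noon and 92% for autumn, on the ground “The loss is therefore about one equivalent of impurity”.

**The result.** The simulation gives neither: noon 95.0%, autumn 94.8%.

    catalyst intermediate A ⇌ catalyst intermediate B (K = 1.80, k = 1.80 s⁻¹)
    catalyst intermediate B → free catalyst + product (k = 2.90 s⁻¹)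
    crystals ⇌ product, rate k3*(cs3 - [product]) while solid is left; crystals form when [product] > cs3 (solubility = 11.0 mM, k = 1.40 s⁻¹)
    starting material + protic impurity → quenched substrate (k = 160 L mol⁻¹ s⁻¹)
    starting material + free catalyst → catalyst intermediate A (k = 990 L mol⁻¹ s⁻¹)

**Neighbour flask.** Autumn ends with starting material at 0% and 37.3% of its protic impurity left, an exposure of 0.987 against the 0.648 scaled from north-west. The neighbour is autumn with 1.2 mM of protic impurity. Carrying autumn's exposure over unchanged gives 37.3% of the neighbour's impurity left and 87.5% product. The neighbour flask ends at 88.2% product with 41% of its protic impurity left.

(The earlier runs and the new flask are simulated with constants of no real substance, and the scatter is random.)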